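**Strategy.** Everything rests on cutting the C8–C15 bond of ring D back to a C9–C15 bond, which turns the ring C/D bicyclo[3.2.1]octene into a Diels–Alder-derived bicyclo[2.2.2]octenone. In one radical operation the keto bridge carbon C15 shifts from bridgehead C9 to C8: this closes cyclopentanone ring D, creates quaternary C8 and leaves the C9=C11 alkene. The step exploits the fact that the ring D carbonyl C15 sits on quaternary C8 directly beside the C9–C11 epoxide site of ring C. Its precursor is the resolved bromo ester adduct of oxidised o-cresol and methyl 2-bromoacrylate. Ring A is then joined at C9–C10 by a ketal Claisen rearrangement.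

Key step: step 3

Remark: skeletal atoms carry ent-kaurane numbers throughout; the lactol centre C6 can equilibrate through the open hydroxy aldehyde, so its configuration in the target is taken to be the thermodynamic one.

**Step 1**
Reactants: 1 o-cresol; 2 methyl 2-bromoacrylate
Product: 4 racemic methyl 3-acetoxy-7-bromo-3-methyl-2-oxobicyclo[2.2.2]oct-5-ene-7-carboxylate (acetoxy anti to the alkene, ester syn to the alkene), via acetoxy dienone 3 (not isolated)
Conditions: Pb(OAc)4, AcOH/CH2Cl2, 0 °C; then 2 (5 equiv), toluene, 90 °C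
Reagents that add atoms: lead tetraacetate, Pb(OAc)4, CC(=O)O[Pb](OC(C)=O)(OC(C)=O)OC(C)=O
Why: Wessely oxidation acetoxylates the methyl-bearing ortho carbon, and the dienone is caught in a Diels–Alder reaction in which the bromoacrylate adds syn to the acetoxy group, with its substituted carbon bonded to the diene terminus next to the carbonyl and the ester endo, which sets the relative configuration of C9, C13, C16 and C8 (either C8 epimer would serve, since C8 becomes a radical in step 3).

**Step 2**
Reactants: 4 racemic bromo ester adduct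
Product: 5 methyl (1R,3S,4S,7R)-3-acetoxy-7-bromo-3-methyl-2-oxobicyclo[2.2.2]oct-5-ene-7-carboxylate
Conditions: preparative SFC, amylose tris(3,5-dimethylphenylcarbamate) stationary phase, CO2/MeOH
Reagents that add atoms: none
Why: Resolution by chromatography on a chiral stationary phase separates the enantiomers of the rigid, UV-active adduct without chemical change, and the enantiomer kept has C13 as in the target.

**Step 3**
Reactants: 5 resolved bromo ester adduct
Product: 6 methyl (1S,5R,6S)-6-acetoxy-6-methyl-7-oxobicyclo[3.2.1]oct-2-ene-1-carboxylate (methyl endo, acetoxy exo)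
Conditions: Bu3SnH (1.3 equiv), AIBN (0.2 equiv), syringe pump over 8 h, PhH (0.01 M), 80 °C
Reagents that add atoms: none
Why: Bu3Sn• removes bromine to give the tertiary α-ester radical at C8, which adds 3-exo-trig to the C15 carbonyl carbon; the cyclopropyloxy radical opens by cleavage of C9–C15, so the acyl group moves from C9 to C8 and the spin ends in the C9–C11–C12 allyl radical, which takes hydrogen from the stannane at C12. The closest precedents are the Dowd–Beckwith 1,2-acyl shift and the radical rearrangement of bicyclo[2.2.2]octenones to bicyclo[3.2.1]octenes. Ring D (C8, C14, C13, C16, C15) closes by this 3-exo-trig addition followed by β-scission, a net contraction of the six-membered keto ring by one carbon. The new quaternary stereocentre C8 is fixed by the cage, because the acyl bridge can only slide along one face of the bicycle, so its configuration follows from C13 of resolved 5. The step needs the acyl shift to beat both the vinyl shift and direct reduction, and hydrogen delivery at C12 rather than C9; slow stannane addition at high dilution keeps the shifts reversible so that they drain to the allyl radical, the most stable one, and quaternary C8 beside C9 screens that terminus.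

**Step 4**
Reactants: 6 acetoxy keto ester
Product: 7 methyl (1S,5R,6R)-6-methyl-7-oxobicyclo[3.2.1]oct-2-ene-1-carboxylate (C16 methyl endo)
Conditions: SmI2 (2.5 equiv), THF/MeOH, −78 °C
Reagents that add atoms: none
Why: Reductive cleavage of the α-acetoxy ketone by SmI2 gives an enolate across C15–C16, which methanol protonates kinetically from the open exo face (the C14 side), so the C16 methyl ends endo as in the target.

**Step 5**
Reactants: 7 keto ester
Product: 8 ethylene ketal of 7 (1,3-dioxolane at C15, stereocentres unchanged)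
Conditions: (TMSOCH2)2, TMSOTf (10 mol %), CH2Cl2, −78 → −20 °C
Reagents that add atoms: 1,2-bis(trimethylsilyloxy)ethane, C[Si](C)(C)OCCO[Si](C)(C)C
Why: Noyori ketalisation under aprotic low-temperature conditions masks the C15 ketone without enolising towards C16, which protects it from hydride and locks the C16 stereocentre.

**Step 6**
Reactants: 8 ketal ester
Product: 9 C7 primary alcohol (hydroxymethyl on C8, ketal retained)
Conditions: LiAlH4, THF, 0 °C
Reagents that add atoms: none
Why: Hydride reduction of the neopentyl methyl ester gives the C7 alcohol, while the ketal and the alkene are inert and no stereocentre is touched.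

**Step 7**
Reactants: 9 primary alcohol
Product: 10 TBS ether of 9
Conditions: TBSCl, imidazole, DMF, rt
Reagents that add atoms: tert-butyldimethylsilyl chloride, CC(C)(C)[Si](C)(C)Cl
Why: Silylation of the only hydroxyl gives an ether that is stable to the coming oxidation, hydride and acylation steps and falls off in the final acid step.

**Step 8**
Reactants: 10 silyl ether
Product: 11 C12-exo allylic alcohol of 10 (hydroxyl on the C14 side, alkene still C9=C11)
Conditions: SeO2 (0.5 equiv), t-BuOOH, CH2Cl2, rt
Reagents that add atoms: selenium dioxide, O=[Se]=O; tert-butyl hydroperoxide, CC(C)(C)OO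
Why: Selenium dioxide allylic oxidation (ene reaction, then [2,3]-sigmatropic shift) can only use the C12 hydrogens, C8 being quaternary, and both events occur on the exo face, so the C12 hydroxyl is set exo and the alkene returns to C9=C11.

**Step 9**
Reactants: 12 4,4-dimethylcyclohex-2-en-1-one
Product: 13 4,4-dimethylcyclohexa-2,5-dien-1-one
Conditions: IBX, DMSO, 80 °C
Reagents that add atoms: none
Why: IBX dehydrogenation of the saturated α,β-positions gives the symmetrical cross-conjugated dienone, with no stereocentre formed.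

**Step 10**
Reactants: 13 dienone
Product: 14 (R)-4,4-dimethyl-5-vinylcyclohex-2-en-1-one
Conditions: KBF3(CH=CH2) (1.2 equiv), [Rh(cod)2]BF4 (3 mol %), (R)-BINAP, Et3N, toluene/H2O, 60 °C
Reagents that add atoms: potassium vinyltrifluoroborate, [K+].C=C[B-](F)(F)F
Why: Rhodium-catalysed asymmetric 1,4-addition (Hayashi–Miyaura type) of the vinyl group to one of the two homotopic enone arms desymmetrises the dienone, and the (R)-BINAP complex is expected, by analogy with additions to cyclohex-2-enone, to set C5 as drawn.

**Step 11**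
Reactants: 14 vinyl enone
Product: 15 (5S,6S)-4,4,6-trimethyl-5-vinylcyclohex-2-en-1-one (5,6-trans)
Conditions: LDA, THF, −78 °C; MeI, −78 → −20 °C
Reagents that add atoms: iodomethane, CI
Why: The only enolisable position is C10 (C4 is quaternary), so enolate alkylation anti to the vinyl group installs the C20 methyl, and the C10 configuration is immaterial because C10 becomes trigonal in step 13.

**Step 12**
Reactants: 15 methylated vinyl enone
Product: 17 (5,6-trans)-5-(dimethoxymethyl)-1,1-dimethoxy-4,4,6-trimethylcyclohex-2-ene (C1 ketal, C6 acetal), via keto aldehyde 16 (not isolated)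
Conditions: O3, CH2Cl2/MeOH, −78 °C; Me2S; then HC(OMe)3, CSA (cat.), MeOH, rt
Reagents that add atoms: trimethyl orthoformate, COC(OC)OC; methanol, CO
Why: Ozonolysis cleaves the electron-rich vinyl group in preference to the hindered conjugated alkene (the selectivity known for carvone-type substrates), and acid-catalysed acetalisation then converts the C6 aldehyde and the C1 ketone into their dimethyl acetals faster than C5 can epimerise.

**Step 13**
Reactants: 11 allylic alcohol; 17 ring A ketal (3 equiv)
Product: 19 ring A enone (C1=O, C2=C3) joined through quaternary C10 to C9 of the bicycle (ring A exo on C9, alkene C11=C12, C9 trans to C6 on ring A), via allyl dienyl ether 18 (not isolated)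
Conditions: EtCO2H (10 mol %), xylene, 140 °C, MeOH distilled off
Reagents that add atoms: none
Why: In this Johnson-type ketal Claisen rearrangement, exchange of the C12 hydroxyl into the ketal and loss of methanol can only give the cross-conjugated allyl dienyl ether (C4 is quaternary), whose [3,3] shift forms C9–C10 suprafacially on the exo face of ring C and, on ring A, anti to the pseudoaxial C5 substituent, which sets quaternary C10 and returns the C1 enone (the C9 centre formed here is erased in step 18).

**Step 14**
Reactants: 19 enone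
Product: 20 C1 allylic alcohol (hydroxyl cis to the C10 methyl)
Conditions: NaBH4, CeCl3·7H2O, MeOH, −40 °C
Reagents that add atoms: none
Why: In this Luche 1,2-reduction hydride adds to C1 from the face opposite the pseudoaxial C10 methyl, so the C1 hydroxyl ends equatorial and cis to that methyl, as the target requires.

**Step 15**
Reactants: 20 allylic alcohol
Product: 21 2,3-epoxy alcohol (epoxide cis to the C1 hydroxyl)
Conditions: VO(acac)2 (5 mol %), t-BuOOH, CH2Cl2, 0 °C → rt
Reagents that add atoms: tert-butyl hydroperoxide, CC(C)(C)OO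
Why: Vanadium-catalysed hydroxyl-directed epoxidation delivers oxygen to C2=C3 syn to the C1 hydroxyl, onto the face an undirected reagent would avoid, and leaves the remote C11=C12 alkene alone.

**Step 16**
Reactants: 21 epoxy alcohol
Product: 22 1,2-cis-diol (C3 now methylene)
Conditions: LiAlH4, THF, 65 °C
Reagents that add atoms: none
Why: Hydride opens the epoxide by trans-diaxial (Fürst–Plattner) attack at C3, the carbon remote from the carbinol, from the face opposite the oxygen, which leaves the C2 hydroxyl axial and cis to the C1 hydroxyl.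

**Step 17**
Reactants: 22 diol
Product: 23 1,2-diacetate
Conditions: Ac2O, pyridine, DMAP, 40 °C
Reagents that add atoms: acetic anhydride, CC(=O)OC(C)=O
Why: DMAP-catalysed acetylation of the only two free hydroxyls gives the diacetate without change at any stereocentre.

**Step 18**
Reactants: 23 diacetate
Product: 24 C12 allylic bromide with the alkene moved to C9=C11
Conditions: NBS, AIBN (cat.), K2CO3, PhCF3, 80 °C
Reagents that add atoms: N-bromosuccinimide, O=C1CCC(=O)N1Br
Why: In this Wohl–Ziegler bromination the bromine atom abstracts H9, the only hydrogen whose C–H bond overlaps an alkene π system and by far the weakest, and the C9–C11–C12 allyl radical takes bromine at the accessible C12 end, which moves the alkene to C9=C11 and makes C9 trigonal.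

**Step 19**
Reactants: 24 allylic bromide
Product: 25 C9=C11 alkene with C12 methylene
Conditions: Bu3SnH, AIBN, PhH, 80 °C
Reagents that add atoms: none
Why: Stannane reduction of the allylic bromide passes through the same allyl radical, which accepts hydrogen at C12 because C9 lies between quaternary C8 and C10, so the C9=C11 alkene is kept (the regiochemistry of step 3).

**Step 20**
Reactants: 25 protected alkene
Product: 27 lactol ketone (the 9(11)-ene of the target), via hydroxy keto aldehyde 26 (not isolated)
Conditions: 1 M HCl, THF, rt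
Reagents that add atoms: water, O
Why: Aqueous acid hydrolyses the dioxolane, the silyl ether and the dimethyl acetal in one operation, and the freed C6 aldehyde closes onto the C7 hydroxyl to the seven-membered lactol, in which C6 (and, through the open aldehyde, C5 if needed) settles to the thermodynamic configuration.

**Step 21**
Reactants: 27 lactol alkene
Product: 28 target CNP0210140.1
Conditions: DMDO, acetone, 0 °C
Reagents that add atoms: dimethyldioxirane, CC1(C)OO1
Why: Epoxidation of the only alkene with DMDO should occur on the exo face (the C14 side), the endo face being screened by C1 with its acetoxy group, the C15 carbonyl bridge and the endo C16 methyl, which sets C9 and C11.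

**Compound list**

1 | o-cresol | Cc1ccccc1O | starting material
2 | methyl 2-bromoacrylate | COC(=O)C(Br)=C | starting material
3 | 6-acetoxy-6-methylcyclohexa-2,4-dien-1-one (racemic) | CC(=O)OC1(C)C=CC=CC1=O | intermediate
4 | racemic methyl 3-acetoxy-7-bromo-3-methyl-2-oxobicyclo[2.2.2]oct-5-ene-7-carboxylate (one enantiomer drawn) | COC(=O)[C@@]1(Br)C[C@H]2C=C[C@@H]1C(=O)[C@@]2(C)OC(C)=O | intermediate
5 | methyl (1R,3S,4S,7R)-3-acetoxy-7-bromo-3-methyl-2-oxobicyclo[2.2.2]oct-5-ene-7-carboxylate | COC(=O)[C@@]1(Br)C[C@H]2C=C[C@@H]1C(=O)[C@@]2(C)OC(C)=O | intermediate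
6 | methyl (1S,5R,6S)-6-acetoxy-6-methyl-7-oxobicyclo[3.2.1]oct-2-ene-1-carboxylate | COC(=O)[C@]12C=CC[C@H](C1)[C@](C)(OC(C)=O)C2=O | intermediate
7 | methyl (1S,5R,6R)-6-methyl-7-oxobicyclo[3.2.1]oct-2-ene-1-carboxylate (methyl endo) | COC(=O)[C@]12C=CC[C@H](C1)[C@@H](C)C2=O | intermediate
8 | ethylene ketal of 7 (dioxolane at C15) | COC(=O)[C@]12C=CC[C@H](C1)[C@@H](C)C23OCCO3 | intermediate
9 | C7 primary alcohol from 8 | OC[C@]12C=CC[C@H](C1)[C@@H](C)C23OCCO3 | intermediate
10 | TBS ether of 9 | CC(C)(C)[Si](C)(C)OC[C@]12C=CC[C@H](C1)[C@@H](C)C23OCCO3 | intermediate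
11 | C12-exo allylic alcohol of 10 | CC(C)(C)[Si](C)(C)OC[C@]12C=C[C@H](O)[C@H](C1)[C@@H](C)C23OCCO3 | intermediate
12 | 4,4-dimethylcyclohex-2-en-1-one | CC1(C)CCC(=O)C=C1 | starting material
13 | 4,4-dimethylcyclohexa-2,5-dien-1-one | CC1(C)C=CC(=O)C=C1 | intermediate
14 | (R)-4,4-dimethyl-5-vinylcyclohex-2-en-1-one | O=C1C=CC(C)(C)[C@@H](C=C)C1 | intermediate
15 | (5S,6S)-4,4,6-trimethyl-5-vinylcyclohex-2-en-1-one | O=C1C=CC(C)(C)[C@@H](C=C)[C@@H]1C | intermediate
16 | trans-2,6,6-trimethyl-3-oxocyclohex-4-ene-1-carbaldehyde (C6 aldehyde) | O=C1C=CC(C)(C)[C@@H](C=O)[C@@H]1C | intermediate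
17 | (5,6-trans)-5-(dimethoxymethyl)-1,1-dimethoxy-4,4,6-trimethylcyclohex-2-ene | COC1(OC)C=CC(C)(C)[C@@H](C(OC)OC)[C@@H]1C | intermediate
18 | allyl dienyl ether (C12–O–C1; C1=C10 and C2=C3 in ring A) | CC(C)(C)[Si](C)(C)OC[C@]12C=C[C@H](OC4=C(C)[C@H](C(OC)OC)C(C)(C)C=C4)[C@H](C1)[C@@H](C)C23OCCO3 | intermediate
19 | Claisen product: ring A enone joined C10–C9 to the bicycle, alkene C11=C12 | O=C1C=CC(C)(C)[C@@H](C(OC)OC)[C@]1(C)[C@@H]2C=C[C@@H]3C[C@@]2(CO[Si](C)(C)C(C)(C)C)C4(OCCO4)[C@@H]3C | intermediate
20 | C1 allylic alcohol of 19 | O[C@H]1C=CC(C)(C)[C@@H](C(OC)OC)[C@]1(C)[C@@H]2C=C[C@@H]3C[C@@]2(CO[Si](C)(C)C(C)(C)C)C4(OCCO4)[C@@H]3C | intermediate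
21 | 2,3-epoxy-1-ol (epoxide cis to hydroxyl) | O[C@H]1[C@H]5O[C@H]5C(C)(C)[C@@H](C(OC)OC)[C@]1(C)[C@@H]2C=C[C@@H]3C[C@@]2(CO[Si](C)(C)C(C)(C)C)C4(OCCO4)[C@@H]3C | intermediate
22 | 1,2-cis-diol | O[C@H]1[C@@H](O)CC(C)(C)[C@@H](C(OC)OC)[C@]1(C)[C@@H]2C=C[C@@H]3C[C@@]2(CO[Si](C)(C)C(C)(C)C)C4(OCCO4)[C@@H]3C | intermediate
23 | 1,2-diacetate | CC(=O)O[C@H]1[C@@H](OC(C)=O)CC(C)(C)[C@@H](C(OC)OC)[C@]1(C)[C@@H]2C=C[C@@H]3C[C@@]2(CO[Si](C)(C)C(C)(C)C)C4(OCCO4)[C@@H]3C | intermediate
24 | C12 allylic bromide, alkene C9=C11 | CC(=O)O[C@H]1[C@@H](OC(C)=O)CC(C)(C)[C@@H](C(OC)OC)[C@]1(C)C2=C[C@H](Br)[C@@H]3C[C@@]2(CO[Si](C)(C)C(C)(C)C)C4(OCCO4)[C@@H]3C | intermediate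
25 | C9=C11 alkene, fully protected | CC(=O)O[C@H]1[C@@H](OC(C)=O)CC(C)(C)[C@@H](C(OC)OC)[C@]1(C)C2=CC[C@@H]3C[C@@]2(CO[Si](C)(C)C(C)(C)C)C4(OCCO4)[C@@H]3C | intermediate
26 | hydroxy keto aldehyde (C6 aldehyde, C7 hydroxyl, C15 ketone) | CC(=O)O[C@H]1[C@@H](OC(C)=O)CC(C)(C)[C@@H](C=O)[C@]1(C)C2=CC[C@@H]3C[C@@]2(CO)C(=O)[C@@H]3C | intermediate
27 | lactol ketone, 9(11)-ene of the target | CC(=O)O[C@H]1CC(C)(C)[C@H]2[C@H](O)OC[C@@]34C[C@@H](CC=C3[C@]2(C)[C@H]1OC(C)=O)[C@@H](C)C4=O | intermediate
28 | CNP0210140.1 | CC(=O)O[C@H]1CC(C)(C)[C@H]2[C@H](O)OC[C@@]34C[C@@H](C[C@H]5O[C@]53[C@]2(C)[C@H]1OC(C)=O)[C@@H](C)C4=O | target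

**Step count.** Total: 21 steps. Longest linear sequence: 17 steps (steps 1–8, then 13–21); the ring A branch (steps 9–12) is 4 steps.

**Steps most likely to fail**

Step 13 (ketal Claisen union). The hindered allylic alcohol may ionise or decompose under acid and heat before the crowded mixed ketal can form and eliminate. The fallback makes the enol ether without acid. From 17, brief treatment with wet silica gel should hydrolyse only the conjugated ketal to the enone acetal F1. Hydrazine gives the hydrazone F2, and iodine with tetramethylguanidine (Barton vinyl iodide synthesis) the dienyl iodide F3. Copper-catalysed C–O coupling of F3 with 11 (CuI, 3,4,7,8-tetramethyl-1,10-phenanthroline, Cs2CO3, toluene, 80 °C) should give ether 18 under basic conditions. Heating to 130 °C then rearranges it to 19, where the route is rejoined.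

Step 18 (allylic bromination with transposition). Bromine atom attack at other C–H bonds, or ionic addition of bromine across C11=C12, may outrun abstraction of H9. The fallback does the transposition by oxidation. From 23, CrO3·3,5-dimethylpyrazole (CH2Cl2, −20 °C) should oxidise the allylic position with transposition to the enone F4 (C9=C11–C12=O). Luche reduction gives the allylic alcohol F5, and phenyl chlorothionoformate with pyridine the thionocarbonate F6. Barton–McCombie reduction (Bu3SnH, AIBN) passes through the same allyl radical and returns to the route at 25.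

Step 3 (radical acyl shift). The stabilised, electrophilic α-ester radical may be reduced by the stannane, or add to the alkene, before it attacks the ketone carbon. The fallback makes the radical nucleophilic. From 1, dienone 3 is trapped with 2-bromoacrolein to give the aldehyde adduct F7 (either C8 epimer serves). NaBH4 at −78 °C should reduce only the aldehyde to the bromohydrin F8, and TBSCl gives the silyl ether F9, which is resolved as in step 2. Bu3SnH then generates a tertiary alkyl radical, the polarity-matched case of the Dowd–Beckwith acyl shift, and should give the ring-contracted ketone F10. SmI2/MeOH gives the ketone F11, and ketalisation as in step 5 returns to the route at 10, so that steps 6 and 7 fall away.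

**Further compounds**

F1 | step 13 | (5,6-trans)-5-(dimethoxymethyl)-4,4,6-trimethylcyclohex-2-en-1-one | O=C1C=CC(C)(C)[C@@H](C(OC)OC)[C@@H]1C
F2 | step 13 | hydrazone of F1 | NN=C1C=CC(C)(C)[C@@H](C(OC)OC)[C@@H]1C
F3 | step 13 | 5-(dimethoxymethyl)-1-iodo-4,4,6-trimethylcyclohexa-1(6),2-diene (dienyl iodide) | CC1=C(I)C=CC(C)(C)[C@H]1C(OC)OC
F4 | step 18 | C12 enone of 23 (C9=C11–C12=O) | CC(=O)O[C@H]1[C@@H](OC(C)=O)CC(C)(C)[C@@H](C(OC)OC)[C@]1(C)C2=CC(=O)[C@@H]3C[C@@]2(CO[Si](C)(C)C(C)(C)C)C4(OCCO4)[C@@H]3C
F5 | step 18 | C12-endo allylic alcohol from F4 | CC(=O)O[C@H]1[C@@H](OC(C)=O)CC(C)(C)[C@@H](C(OC)OC)[C@]1(C)C2=C[C@@H](O)[C@@H]3C[C@@]2(CO[Si](C)(C)C(C)(C)C)C4(OCCO4)[C@@H]3C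
F6 | step 18 | O-phenyl thionocarbonate of F5 | CC(=O)O[C@H]1[C@@H](OC(C)=O)CC(C)(C)[C@@H](C(OC)OC)[C@]1(C)C2=C[C@@H](OC(=S)Oc5ccccc5)[C@@H]3C[C@@]2(CO[Si](C)(C)C(C)(C)C)C4(OCCO4)[C@@H]3C
F7 | step 3 | 3-acetoxy-7-bromo-3-methyl-2-oxobicyclo[2.2.2]oct-5-ene-7-carbaldehyde | O=C[C@@]1(Br)C[C@H]2C=C[C@@H]1C(=O)[C@@]2(C)OC(C)=O
F8 | step 3 | 7-bromo-7-(hydroxymethyl) analogue (bromohydrin) | OC[C@@]1(Br)C[C@H]2C=C[C@@H]1C(=O)[C@@]2(C)OC(C)=O
F9 | step 3 | TBS ether of F8 | CC(C)(C)[Si](C)(C)OC[C@@]1(Br)C[C@H]2C=C[C@@H]1C(=O)[C@@]2(C)OC(C)=O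
F10 | step 3 | 6-acetoxy-6-methyl-1-(silyloxymethyl)bicyclo[3.2.1]oct-2-en-7-one | CC(C)(C)[Si](C)(C)OC[C@]12C=CC[C@H](C1)[C@](C)(OC(C)=O)C2=O
F11 | step 3 | 6-endo-methyl-1-(silyloxymethyl)bicyclo[3.2.1]oct-2-en-7-one | CC(C)(C)[Si](C)(C)OC[C@]12C=CC[C@H](C1)[C@@H](C)C2=O
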